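**Synthesis outline**

- Cuts: the alkyl C6–O bond of the ester on the cyclobutane carboxyl that is cis to both guaiacyl groups, and the acyl–O bond of the ester on the carboxyl trans to them, so one bicyclic alcohol serves both arms. Then the two aryl–carbon bonds at the cyclobutane, leaving a bought trans-1,3-disubstituted cyclobutane and a protected 4-iodoguaiacol. In the alcohol, the C4a–C7a, C5–C6 and C6–C7 bonds (Pauson–Khand), leaving a nitrogen-tethered 1,7-enyne.
- Forward order: the piperidine and cyclopentenone rings of the amine unit close together in the Pauson–Khand step. The four-membered ring is bought and receives its two aryl groups by directed C–H arylation. The two amine units are then attached one after the other as esters; the N-methyl groups and phenols are unveiled last.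
- Enabling feature: on the cyclobutane, the carboxyl carbon C1 lies between the two ring methylenes C2 and C4, each with one hydrogen on the face of a C1 carboxamide, while the C3 carboxyl sits on the other face. A chelating amide at C1 reaches exactly these two C–H bonds and gives the pattern of the target: both aryl groups cis to each other and to the C1 carboxyl, trans to the C3 carboxyl. Dimerisation of a ferulate does not give this pattern.
- Stereochemistry: C4 is bought; C4a comes from the Pauson–Khand step (directed by the C4 methyl), C7a from hydrogenation, C7 from equilibration, C6 from hydride addition. The same alcohol is esterified with retention (acylation, arm on C3) and with inversion (Mitsunobu, arm on C1). The trans relation of the two carboxyl carbons is bought and the palladacycle places both aryl groups cis to the amide.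

Key step: step 9

Remark: ring positions of the bicyclic amine follow cyclopenta[c]pyridine numbering (1, 2 = nitrogen, 3, 4, 4a, 5, 6, 7, 7a); in the discussion of the cyclobutane (not in systematic names) C1 is the carboxyl-bearing carbon cis to both aryl groups, C2 and C4 carry the aryl groups, C3 carries the other carboxyl.

Remark: the ring nitrogen is kept as its tert-butyl carbamate through both esterifications and is turned into N-methyl only afterwards, so that no tertiary amine meets alkaline hydrogen peroxide and no zwitterionic amino acid has to be handled. The diarylcyclobutane core of 17 and 18 has a mirror plane through C1 and C3, so the absolute configuration of the target rests on the amine unit alone.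

Remark: which face of the C6 ketone LiBH(sec-Bu)3 attacks (step 6) is a prediction from 2-alkylcyclopentanone behaviour, not an established result for this ring system; a fallback is given.

**Route**

Step 1
Reactants: 1 (S)-3-[(tert-butoxycarbonyl)amino]-2-methylpropanoic acid
Product: 2 tert-butyl [(S)-3-hydroxy-2-methylpropyl]carbamate
Conditions: BH3·SMe2, THF, 0 °C to rt; MeOH quench
Reagents that add atoms: none
Why: Borane reduces the free carboxylic acid through an acyloxyborane much faster than it touches the carbamate, and nothing in the medium can enolise the stereocentre, so the S configuration should be kept (chemoselective borane reduction of a carboxylic acid).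

Step 2
Reactants: 2 tert-butyl [(S)-3-hydroxy-2-methylpropyl]carbamate
Product: 4 tert-butyl [(R)-2-methylbut-3-en-1-yl]carbamate, via aldehyde 3 (not isolated)
Conditions: Dess–Martin periodinane, NaHCO3, CH2Cl2, 0 °C to rt; then Ph3P=CH2 (from Ph3PCH3Br, KN(SiMe3)2, excess), THF, −78 to 0 °C
Reagents that add atoms: methyltriphenylphosphonium bromide C[P+](c1ccccc1)(c1ccccc1)c1ccccc1.[Br-]
Why: Buffered Dess–Martin oxidation gives the α-branched aldehyde without enolisation, and immediate Wittig methylenation at low temperature turns it into the terminal alkene before the stereocentre can epimerise; the descriptor changes from S to R only through the priority change.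

Step 3
Reactants: 4 tert-butyl [(R)-2-methylbut-3-en-1-yl]carbamate; 5 1-bromobut-2-yne
Product: 6 tert-butyl (but-2-yn-1-yl)[(R)-2-methylbut-3-en-1-yl]carbamate
Conditions: NaH, DMF, 0 °C to rt
Reagents that add atoms: none
Why: The sodium salt of the carbamate displaces the primary propargylic bromide in an SN2 reaction, giving the nitrogen-tethered 1,7-enyne without touching the allylic stereocentre (N-alkylation of a carbamate).

Step 4
Reactants: 6 tert-butyl (but-2-yn-1-yl)[(R)-2-methylbut-3-en-1-yl]carbamate
Product: 8 tert-butyl (4R,4aR)-4,7-dimethyl-6-oxo-1,3,4,4a,5,6-hexahydro-2H-cyclopenta[c]pyridine-2-carboxylate, via dicobalt hexacarbonyl alkyne complex 7 (not isolated)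
Conditions: Co2(CO)8 (1.1 equiv), CH2Cl2, rt; then N-methylmorpholine N-oxide, 0 °C to rt
Reagents that add atoms: dicobalt octacarbonyl [C-]#[O+].[C-]#[O+].[C-]#[O+].[C-]#[O+].[C-]#[O+].[C-]#[O+].[C-]#[O+].[C-]#[O+].[Co].[Co]
Why: Intramolecular Pauson–Khand reaction: once the N-oxide has removed a carbonyl ligand as CO2, the alkyne–Co2(CO)6 complex inserts the tethered alkene and then CO in a formal [2+2+1] cycloaddition that closes the piperidine ring (C4a–C7a) and the cyclopentenone ring (C5–C6, C6–C7) together, and the C4 methyl should sit pseudo-equatorial in the chair-like insertion transition state so that H-4a ends cis to it (4aR).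

Step 5
Reactants: 8 tert-butyl (4R,4aR)-4,7-dimethyl-6-oxo-1,3,4,4a,5,6-hexahydro-2H-cyclopenta[c]pyridine-2-carboxylate
Product: 10 tert-butyl (4R,4aR,7R,7aS)-4,7-dimethyl-6-oxooctahydro-2H-cyclopenta[c]pyridine-2-carboxylate, via C7-epimeric ketone 9 (not isolated)
Conditions: H2 (4 atm), 10% Pd/C, EtOAc, rt; filter; then NaOMe (substoichiometric), MeOH, rt
Reagents that add atoms: none
Why: Heterogeneous hydrogenation of the enone should add both hydrogens to C7=C7a from the face that carries H-4a, fixing the cis ring fusion (7aS), and the C7 methyl, first formed cis to C1, is then equilibrated through the enolate to the more stable position trans to C1 (7R) (enone hydrogenation followed by base epimerisation next to a ketone).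

Step 6
Reactants: 10 tert-butyl (4R,4aR,7R,7aS)-4,7-dimethyl-6-oxooctahydro-2H-cyclopenta[c]pyridine-2-carboxylate
Product: 11 tert-butyl (4R,4aR,6S,7R,7aS)-6-hydroxy-4,7-dimethyloctahydro-2H-cyclopenta[c]pyridine-2-carboxylate
Conditions: LiBH(sec-Bu)3, THF, −78 °C; then aq. NaOH, H2O2, 0 °C
Reagents that add atoms: none
Why: The bulky trialkylborohydride should add to the cyclopentanone from the side of the C7 hydrogen, anti to the adjacent C7 methyl, as it does with 2-alkylcyclopentanones, so the new hydroxyl stands cis to the C7 methyl (6S) (ketone reduction with a hindered hydride).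

Step 7
Reactants: 12 trans-3-(methoxycarbonyl)cyclobutane-1-carboxylic acid
Product: 14 methyl trans-3-(quinolin-8-ylcarbamoyl)cyclobutane-1-carboxylate, via acid chloride 13 (not isolated)
Conditions: (COCl)2, cat. DMF, CH2Cl2, 0 °C to rt; evaporate; then 8-aminoquinoline, pyridine, CH2Cl2, 0 °C to rt
Reagents that add atoms: oxalyl chloride (chlorine of 13) O=C(Cl)C(=O)Cl; 8-aminoquinoline Nc1cccc2cccnc12
Why: Acylation of the weakly nucleophilic 8-aminoquinoline by the acid chloride installs the N,N-bidentate auxiliary, and the weak base pyridine avoids ketene formation so the trans relation of the two ring substituents is kept (amide formation through an acid chloride).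

Step 8
Reactants: 15 4-iodo-2-methoxyphenol
Product: 16 1-(benzyloxy)-4-iodo-2-methoxybenzene
Conditions: BnBr, K2CO3, DMF, rt
Reagents that add atoms: benzyl bromide BrCc1ccccc1
Why: Williamson etherification masks the phenol, which would otherwise interfere with the palladium chemistry, the amide activation and the Mitsunobu reaction; the benzyl ether is removed by hydrogenolysis at the end.

Step 9
Reactants: 14 methyl trans-3-(quinolin-8-ylcarbamoyl)cyclobutane-1-carboxylate; 16 1-(benzyloxy)-4-iodo-2-methoxybenzene
Product: 17 methyl 2,4-bis[4-(benzyloxy)-3-methoxyphenyl]-3-(quinolin-8-ylcarbamoyl)cyclobutane-1-carboxylate (both aryl groups cis to the amide and trans to the ester)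
Conditions: Pd(OAc)2 (10 mol %), AgOAc (3 equiv), 16 (4 equiv), toluene, 110 °C, sealed tube
Reagents that add atoms: none
Why: The quinoline nitrogen and the deprotonated amide nitrogen of 14 chelate divalent palladium, acetate-assisted concerted metalation–deprotonation cleaves the ring C–H bond at C2 on the amide face to give a five-membered palladacycle cis-fused to the cyclobutane, oxidative addition of 16 leads to tetravalent palladium, and reductive elimination forms the aryl–C2 bond with retention while AgOAc takes up iodide as AgI; the cycle then repeats at C4. The closest known reaction type is the 8-aminoquinoline-directed, Pd(OAc)2-catalysed β-C(sp3)–H arylation of cycloalkanecarboxamides with aryl iodides, which is established for single and double arylation of cyclobutanecarboxamides. No ring of the product is closed, since the four-membered ring is bought and the only ring formed is the transient palladacycle. The two new stereocentres at C2 and C4 are controlled by the chelate, which reaches only the hydrogens cis to the C1 carboxamide, so both aryl groups end cis to the amide and, because the C3 ester was trans to the amide from the start, trans to the ester. The step needs face selectivity, complete double arylation and no epimerisation at C1 or C3: the substrate offers exactly two equivalent cis β-C–H bonds with the ester out of the way on the other face, excess 16 drives the second arylation, and acetate is too weak a base to enolise the ester or amide.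

Step 10
Reactants: 17 methyl 2,4-bis[4-(benzyloxy)-3-methoxyphenyl]-3-(quinolin-8-ylcarbamoyl)cyclobutane-1-carboxylate
Product: 18 2,4-bis[4-(benzyloxy)-3-methoxyphenyl]-3-(quinolin-8-ylcarbamoyl)cyclobutane-1-carboxylic acid (carboxyl trans to both aryl groups)
Conditions: LiOH, THF/MeOH/H2O, rt to 40 °C; then aq. HCl to pH 4
Reagents that add atoms: lithium hydroxide [Li+].[OH-]
Why: Hydroxide saponifies the methyl ester while the quinolyl amide, deprotonated in this medium, resists attack and protects its own α-carbon, and the ester-bearing carbon already has the stable trans relation to both aryl groups, so no stereocentre should change (ester saponification).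

Step 11
Reactants: 18 diaryl cyclobutane monoacid amide; 11 tert-butyl (4R,4aR,6S,7R,7aS)-6-hydroxy-4,7-dimethyloctahydro-2H-cyclopenta[c]pyridine-2-carboxylate
Product: 19 C3 ester of 18 with 11 (6S, ester oxygen cis to the C7 methyl), quinolyl amide in place
Conditions: EDC·HCl, DMAP, CH2Cl2, rt
Reagents that add atoms: none
Why: Steglich esterification: the carbodiimide-activated acid passes through the acylpyridinium ion to the C6 hydroxyl, the C6–O bond is not broken so C6 keeps its configuration, and the activated carboxyl is the one already trans to both aryl groups, so its α-carbon has no driving force to epimerise.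

Step 12
Reactants: 19 C3 ester of 18 with 11, quinolyl amide in place
Product: 21 monoester monoacid with the free C1 carboxyl cis to both aryl groups, via N-Boc imide 20 (not isolated)
Conditions: Boc2O, DMAP, MeCN, rt to 40 °C; evaporate; then LiOH, H2O2, THF/H2O, 0 °C; Na2SO3; aq. HCl to pH 4
Reagents that add atoms: di-tert-butyl dicarbonate (Boc group of 20) CC(C)(C)OC(=O)OC(=O)OC(C)(C)C; hydrogen peroxide OO
Why: tert-Butoxycarbonylation of the anilide nitrogen turns the robust amide into a twisted N-acyl carbamate, whose acyl carbonyl is attacked at 0 °C by the small, weakly basic hydroperoxide anion, so the C1 carboxyl should be released without enolisation and without loss of the hindered C6 ester or the ring carbamate (amide activation followed by hydroperoxide cleavage of an imide).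

Step 13
Reactants: 21 monoester monoacid; 11 tert-butyl (4R,4aR,6S,7R,7aS)-6-hydroxy-4,7-dimethyloctahydro-2H-cyclopenta[c]pyridine-2-carboxylate
Product: 22 bis(N-Boc) diester, dibenzyl ether (C3 arm 6S, C1 arm 6R)
Conditions: PPh3, diisopropyl azodicarboxylate, THF, 0 °C to rt
Reagents that add atoms: none
Why: Mitsunobu reaction: the C6 hydroxyl of a second molecule of 11 becomes an oxyphosphonium leaving group and the carboxylate of 21 displaces it from the opposite face, anti to the C7 methyl, which inverts C6 (6R, oxygen trans to the C7 methyl) and uses the hindered acid only as a nucleophile, so its α-carbon, cis to both aryl groups, never belongs to an acylating species.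

Step 14
Reactants: 22 bis(N-Boc) diester, dibenzyl ether
Product: 24 N,N'-dimethyl diester, dibenzyl ether of the target, via bis-secondary amine 23 (not isolated)
Conditions: 4 M HCl in dioxane, CH2Cl2, 0 °C to rt; evaporate; then aq. CH2O, NaBH(OAc)3, i-Pr2NEt, ClCH2CH2Cl, rt
Reagents that add atoms: formaldehyde C=O
Why: Acidolysis of both tert-butyl carbamates gives the bis-secondary amine (as its hydrochloride), which is methylated on both nitrogens by reductive amination with formaldehyde and NaBH(OAc)3 under conditions that leave the esters, the benzyl ethers and every stereocentre alone (Boc removal followed by reductive amination).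

Step 15
Reactants: 24 N,N'-dimethyl diester, dibenzyl ether of the target
Product: 25 target CNP0283097.4
Conditions: H2 (1 atm), 10% Pd/C, AcOH, MeOH/EtOAc, rt; then aq. NaHCO3
Reagents that add atoms: none
Why: Hydrogenolysis of the two benzyl aryl ethers over palladium should free both phenols, with acetic acid keeping the amines protonated so they do not slow the catalyst, while the esters, the arylcyclobutane and all stereocentres are inert (catalytic hydrogenolysis).

**Compound list**

1 | (S)-3-[(tert-butoxycarbonyl)amino]-2-methylpropanoic acid | OC(=O)[C@@H](C)CNC(=O)OC(C)(C)C | starting material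
2 | tert-butyl [(S)-3-hydroxy-2-methylpropyl]carbamate | OC[C@@H](C)CNC(=O)OC(C)(C)C | intermediate
3 | tert-butyl [(S)-2-methyl-3-oxopropyl]carbamate | O=C[C@@H](C)CNC(=O)OC(C)(C)C | intermediate
4 | tert-butyl [(R)-2-methylbut-3-en-1-yl]carbamate | C=C[C@@H](C)CNC(=O)OC(C)(C)C | intermediate
5 | 1-bromobut-2-yne | CC#CCBr | starting material
6 | tert-butyl (but-2-yn-1-yl)[(R)-2-methylbut-3-en-1-yl]carbamate | C=C[C@@H](C)CN(CC#CC)C(=O)OC(C)(C)C | intermediate
7 | hexacarbonyldicobalt complex of the alkyne of 6 | CC12[Co]3(=C=O)(=C=O)(=C=O)[Co]1(=C=O)(=C=O)(=C=O)C23CN(C[C@H](C)C=C)C(=O)OC(C)(C)C | intermediate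
8 | tert-butyl (4R,4aR)-4,7-dimethyl-6-oxo-1,3,4,4a,5,6-hexahydro-2H-cyclopenta[c]pyridine-2-carboxylate (C7=C7a enone) | O=C1C[C@H]2C(CN(C(=O)OC(C)(C)C)C[C@@H]2C)=C1C | intermediate
9 | tert-butyl (4R,4aR,7S,7aS)-4,7-dimethyl-6-oxooctahydro-2H-cyclopenta[c]pyridine-2-carboxylate (cis-fused, C7 methyl cis to C1) | O=C1C[C@H]2[C@H](CN(C(=O)OC(C)(C)C)C[C@@H]2C)[C@@H]1C | intermediate
10 | tert-butyl (4R,4aR,7R,7aS)-4,7-dimethyl-6-oxooctahydro-2H-cyclopenta[c]pyridine-2-carboxylate (cis-fused, C7 methyl trans to C1) | O=C1C[C@H]2[C@H](CN(C(=O)OC(C)(C)C)C[C@@H]2C)[C@H]1C | intermediate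
11 | tert-butyl (4R,4aR,6S,7R,7aS)-6-hydroxy-4,7-dimethyloctahydro-2H-cyclopenta[c]pyridine-2-carboxylate (hydroxyl cis to the C7 methyl) | O[C@H]1C[C@H]2[C@H](CN(C(=O)OC(C)(C)C)C[C@@H]2C)[C@H]1C | intermediate
12 | trans-3-(methoxycarbonyl)cyclobutane-1-carboxylic acid | C1[C@@H](C(=O)OC)C[C@@H]1C(=O)O | starting material
13 | methyl trans-3-(chlorocarbonyl)cyclobutane-1-carboxylate | C1[C@@H](C(=O)OC)C[C@@H]1C(=O)Cl | intermediate
14 | methyl trans-3-(quinolin-8-ylcarbamoyl)cyclobutane-1-carboxylate | C1[C@@H](C(=O)OC)C[C@@H]1C(=O)Nc1cccc2cccnc12 | intermediate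
15 | 4-iodo-2-methoxyphenol | COc1cc(I)ccc1O | starting material
16 | 1-(benzyloxy)-4-iodo-2-methoxybenzene | COc1cc(I)ccc1OCc1ccccc1 | intermediate
17 | methyl 2,4-bis[4-(benzyloxy)-3-methoxyphenyl]-3-(quinolin-8-ylcarbamoyl)cyclobutane-1-carboxylate, aryl groups cis to each other and to the amide, trans to the ester | COc1cc([C@@H]2[C@@H](C(=O)OC)[C@H](c3ccc(OCc4ccccc4)c(OC)c3)[C@@H]2C(=O)Nc2cccc3cccnc23)ccc1OCc1ccccc1 | intermediate
18 | 2,4-bis[4-(benzyloxy)-3-methoxyphenyl]-3-(quinolin-8-ylcarbamoyl)cyclobutane-1-carboxylic acid, same relative configuration | COc1cc([C@@H]2[C@@H](C(=O)O)[C@H](c3ccc(OCc4ccccc4)c(OC)c3)[C@@H]2C(=O)Nc2cccc3cccnc23)ccc1OCc1ccccc1 | intermediate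
19 | (4R,4aR,6S,7R,7aS)-2-Boc-4,7-dimethyloctahydrocyclopenta[c]pyridin-6-yl ester of 18 at C3, quinolyl amide at C1 | COc1cc([C@@H]2[C@@H](C(=O)O[C@H]3C[C@H]4[C@H](CN(C(=O)OC(C)(C)C)C[C@@H]4C)[C@H]3C)[C@H](c3ccc(OCc4ccccc4)c(OC)c3)[C@@H]2C(=O)Nc2cccc3cccnc23)ccc1OCc1ccccc1 | intermediate
20 | N-Boc-N-(quinolin-8-yl) imide of 19 | COc1cc([C@@H]2[C@@H](C(=O)O[C@H]3C[C@H]4[C@H](CN(C(=O)OC(C)(C)C)C[C@@H]4C)[C@H]3C)[C@H](c3ccc(OCc4ccccc4)c(OC)c3)[C@@H]2C(=O)N(C(=O)OC(C)(C)C)c2cccc3cccnc23)ccc1OCc1ccccc1 | intermediate
21 | monoester monoacid: C3 ester as in 19, free C1 carboxyl cis to both aryl groups | COc1cc([C@@H]2[C@@H](C(=O)O[C@H]3C[C@H]4[C@H](CN(C(=O)OC(C)(C)C)C[C@@H]4C)[C@H]3C)[C@H](c3ccc(OCc4ccccc4)c(OC)c3)[C@@H]2C(=O)O)ccc1OCc1ccccc1 | intermediate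
22 | bis(N-Boc) diester, dibenzyl ether: C3 arm 6S, C1 arm 6R | COc1cc([C@@H]2[C@@H](C(=O)O[C@H]3C[C@H]4[C@H](CN(C(=O)OC(C)(C)C)C[C@@H]4C)[C@H]3C)[C@H](c3ccc(OCc4ccccc4)c(OC)c3)[C@@H]2C(=O)O[C@@H]2C[C@H]3[C@H](CN(C(=O)OC(C)(C)C)C[C@@H]3C)[C@H]2C)ccc1OCc1ccccc1 | intermediate
23 | bis-secondary amine diester, dibenzyl ether | COc1cc([C@@H]2[C@@H](C(=O)O[C@H]3C[C@H]4[C@H](CNC[C@@H]4C)[C@H]3C)[C@H](c3ccc(OCc4ccccc4)c(OC)c3)[C@@H]2C(=O)O[C@@H]2C[C@H]3[C@H](CNC[C@@H]3C)[C@H]2C)ccc1OCc1ccccc1 | intermediate
24 | N,N'-dimethyl diester, dibenzyl ether of the target | COc1cc([C@@H]2[C@@H](C(=O)O[C@H]3C[C@H]4[C@H](CN(C)C[C@@H]4C)[C@H]3C)[C@H](c3ccc(OCc4ccccc4)c(OC)c3)[C@@H]2C(=O)O[C@@H]2C[C@H]3[C@H](CN(C)C[C@@H]3C)[C@H]2C)ccc1OCc1ccccc1 | intermediate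
25 | CNP0283097.4 | COc1cc([C@@H]2[C@@H](C(=O)O[C@H]3C[C@H]4[C@H](CN(C)C[C@@H]4C)[C@H]3C)[C@H](c3ccc(O)c(OC)c3)[C@@H]2C(=O)O[C@@H]2C[C@H]3[C@H](CN(C)C[C@@H]3C)[C@H]2C)ccc1O | target

**Step count and risks**

Total step count: 15. Longest linear sequence: 11 steps (steps 1 to 6, then 11 to 15, from 1).

Steps most likely to fail:

Step 12. The acyl carbon to be attacked sits between two cis aryl groups, so hydroperoxide attack may be slow and be diverted to the carbamate carbonyl (returning 19) or to the C6 ester, and long exposure to base may epimerise the ring carbon that must stay cis to both aryl groups. The fallback sets out from 19. Boc activation as in the route gives the N-Boc imide 20, which is opened without peroxide by base-mediated alcoholysis with allyl alcohol and K3PO4 in THF at room temperature to give the allyl ester F3. Deallylation with Pd(PPh3)4 and morpholine under neutral conditions then gives 21, where the route is rejoined.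

Step 13. Both partners are hindered, so the oxyphosphonium ion may eliminate to a cyclopentene or be displaced too slowly, and the azodicarboxylate adduct may be consumed unproductively. The fallback sets out from 11, which is converted with methanesulfonyl chloride and Et3N in CH2Cl2 at 0 °C into the methanesulfonate F4. Thermal SN2 displacement by the caesium salt of 21 (Cs2CO3, DMF, 50 to 60 °C) then forms the same C6–O bond with inversion and gives 22, where the route is rejoined.

Step 6. The convex-face bias of the cis-fused bicycle opposes the directing effect of the C7 methyl, so facial selectivity of hydride addition may be poor or reversed. The fallback sets out from 10 and fixes C6 by substitution instead of by facial selectivity. NaBH4 in MeOH at −20 °C, a small hydride expected to add from the convex face, gives the C6-epimeric alcohol F1 (hydroxyl trans to the C7 methyl). Mitsunobu reaction with 4-nitrobenzoic acid (PPh3, diisopropyl azodicarboxylate, THF) gives the inverted 4-nitrobenzoate F2. Methanolysis with K2CO3 in MeOH returns 11, where the route is rejoined.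

Further compounds
F1 | step 6 | tert-butyl (4R,4aR,6R,7R,7aS)-6-hydroxy-4,7-dimethyloctahydro-2H-cyclopenta[c]pyridine-2-carboxylate (C6 epimer of 11) | O[C@@H]1C[C@H]2[C@H](CN(C(=O)OC(C)(C)C)C[C@@H]2C)[C@H]1C
F2 | step 6 | (4R,4aR,6S,7R,7aS)-2-(tert-butoxycarbonyl)-4,7-dimethyloctahydrocyclopenta[c]pyridin-6-yl 4-nitrobenzoate | O=C(O[C@H]1C[C@H]2[C@H](CN(C(=O)OC(C)(C)C)C[C@@H]2C)[C@H]1C)c1ccc(cc1)[N+](=O)[O-]
F3 | step 12 | allyl ester of 21 at the C1 carboxyl | COc1cc([C@@H]2[C@@H](C(=O)O[C@H]3C[C@H]4[C@H](CN(C(=O)OC(C)(C)C)C[C@@H]4C)[C@H]3C)[C@H](c3ccc(OCc4ccccc4)c(OC)c3)[C@@H]2C(=O)OCC=C)ccc1OCc1ccccc1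
F4 | step 13 | methanesulfonate of 11 | CS(=O)(=O)O[C@H]1C[C@H]2[C@H](CN(C(=O)OC(C)(C)C)C[C@@H]2C)[C@H]1C
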